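## Structural features

Mollicellin A is a tetracyclic depsidone: benzene rings A and B are joined twice, through a diaryl ether oxygen (a5–O–b6) and through an aryl ester (a6–C(=O)–O–b1), and these two links close a central seven-membered dioxepinone. Ring B is fused across b3–b4 to a 2,2-dimethyl-2,3-dihydropyran-4-one, and ring A carries a methyl group (a1), a free hydroxyl (a3) and a formyl group (a4) hydrogen-bonded to that hydroxyl. The target has no stereocentre, so nothing but connectivity and regiochemistry has to be controlled; the only adjacent stereocentres of the route are the transient b5 and b6 of the dione intermediate. The fragile parts are the lactone (an activated aryl ester that alkoxides open), the salicylaldehyde unit, the pyranone (retro-oxa-Michael opening under base) and, on the way, orsellinic-type benzoic acids that lose CO2 when heated with acid. The real difficulty is the ether oxygen, which bridges two carbons (a5 and b6) each flanked by two substituents, the least favourable case for aryl–oxygen coupling; the late choices b4 versus b2 and a4 versus a2 come second. The key step exploits the oxygen pattern of ring B: oxygens at b1 and b3 are meta, b5 carries methyl and b6 the ether oxygen, so ring B is the aromatised form of a 4-aryloxy-5-methylcyclohexane-1,3-dione that an aryloxyacetone (b6, b1, b2) and a crotonate (b5, b4, b3) can build. The hindered ether then becomes an ordinary alkylation of a ring A phenol at a primary carbon.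

## Logic of the disconnections

18 to 16: the a4–CHO bond is cut first. The aldehyde would not survive enolates, acylating acids or oxidation, so it is introduced last. The demand is an ortho-formylation that takes a4 and not a2 and spares lactone and pyranone.

16 to 13 and 14: the b4–C(=O) bond and the b3 O–C(CH3)2 bond are cut, removing the pyranone and five carbons. What remains is a simple depsidone with one free hydroxyl on each ring. The forward step must acylate b4 (not b2, not ring A) and then close through the b3 oxygen.

13 to 11: the lactone bond C(=O)–O(b1) is cut, giving a diaryl ether hydroxy acid. Only the b1 hydroxyl can reach the carboxyl, so the forward step needs activation of a hindered acid but no protecting groups.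

11 to 10: no skeletal bond is cut; ring B is taken back to the cyclohexane-1,3-dione oxidation level. The gain is that the hindered aryl–oxygen bond at b6 becomes an alkyl–oxygen bond and ring B becomes accessible by carbonyl chemistry. The forward step is a dehydrogenation that must tolerate a free acid and a phenol.

10 to 7 and 8: bonds b6–b5 and b2–b3 are cut, which opens ring B into a three-carbon ketone unit already attached to the ring A oxygen and a four-carbon unsaturated ester. The forward step must add through the oxygen-bearing methylene first and close from the methyl group second, and ring A must offer no electrophile to the enolate.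

7 to 5 (through 6): the acid and the a3 hydroxyl are masked as benzyl ester and benzyl ether. The masks are needed only for the ether formation and must come off without base, since an alkoxide would drive the side-chain enolate onto the ester.

5 to 3 and 4: the O–CH2 bond at the a5 oxygen is cut, an SN2 alkylation of a chelated phenol by a primary α-halo ketone. The demand is a base too weak to cyclise the product.

3 to 1 (through 2): the two benzyl–oxygen bonds are cut. The hydrogen bond between the 2-hydroxyl and the carboxyl differentiates the two phenols, so no separate protection of the hydroxyl that must later be alkylated is needed.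

## Other disconnections considered

Alternative 1: The cut removes the lactone carbonyl carbon (bonds a6–C(=O) and C(=O)–O(b1)) and leads to the a6-iodo diaryl ether A1, which keeps the free b1 phenol.
- Forward key step: Pd(OAc)2 with a wide-bite-angle bisphosphine such as Xantphos would be reduced to zerovalent palladium and insert into the a6–I bond. CO insertion would give an acylpalladium that the b1 phenol captures, closing the seven-membered ring to the a3 methyl ether A2. Cleavage of the methyl ether ortho to the formyl group (BCl3) would then give 18.
- In favour: CO is the cheapest one-carbon unit, no hindered acid has to be activated, and the formyl group is already in place, so the a4/a2 question of step 8 does not arise. On that last point it is the better plan.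
- Against: A1 already contains the a5–O–b6 ether, so the worst bond must be made by aryl–oxygen coupling (or SNAr) between two separately built, fully substituted arenes. Oxidative addition at a6 is flanked on both sides, an aldehyde and a phenol must tolerate palladium, CO and base, and a protecting group is added and removed at a3.
- Comparison: both plans pass through the same depsidone skeleton, and the carbonylation is mechanistically the equal of the lactonisation in step 6. The chosen plan makes the ether by SN2 at a primary carbon; two multi-step arenes, a coupling, the carbonylation and a deprotection would exceed eight steps.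

Alternative 2: Ring A itself is cut along a1–a6, a5–a6, a3–a4 and a2–a3, back to the diazo ketoester A3, an aryl ester of ring B whose b6 oxygen carries an alkynyl ether.
- Forward key step: irradiation would expel N2, the Wolff shift would give a vinylketene, and an intramolecular [2+2] addition to the alkynyl ether would give a cyclobutenone. Four-electron opening, six-electron closure and tautomerisation would deliver the phenol A4, closing ring A and the seven-membered ring in one operation.
- In favour: every substituent of ring A is placed by connectivity, and the a4 carbon arrives as a protected hydroxymethyl group (better than a late formylation). The hindered ether is not made by coupling two arenes (equal to the chosen plan), and the conditions are neutral.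
- Against: A3 is costly, because an alkynyl ether on the hindered b6 oxygen needs strongly basic elimination chemistry before the aryl ester and the diazo group can be installed. The ketene–alkyne addition must pass through a medium-ring tether. After A4 the route still needs desilylation and oxidation at a4, debenzylation at b3 and the same pyranone annulation as step 7 (equal on the b4/b2 question).
- Comparison: mechanistically the most elegant, but clearly longer and harder to scale than the chosen plan.

Alternative 3: The cut falls on C(=O)–O(b1) and on a6–a1, so that ring A is grown on the b1 phenol of a finished chromanone.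
- Forward key step: heating the diketo-dioxinone A5 with the bromophenol A6 would release acetone and an acylketene that A6 traps. Base in the same pot would drive aldol closure a6–a1 and dehydration to the aryl orsellinate A7. A copper-mediated intramolecular etherification (CuI, base) between the a5 hydroxyl and the b6 bromide would then give 16, and step 8 would finish.
- In favour: convergent and short. The pyranone is built on a simple phenol before the depsidone exists (better than step 7), no dehydrogenation is needed (better than step 5), and the last step is shared (equal).
- Against: the doubly flanked a5–O–b6 bond is left for a late copper-mediated ring closure on a substrate with a base-labile aryl ester and a base-sensitive chromanone. The bromination leading to A6 must choose b6 over b2, and A5 needs its own preparation.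
- Comparison: in step count Alternative 3 is at least the equal of the chosen plan and probably shorter. The chosen plan is preferred because its ether formation is an ordinary alkylation and its most demanding step comes early on cheap material.

Key step: step 4

Remark on the chemistry: 10 is racemic and is drawn as the diketo tautomer of one trans enantiomer, although it should exist largely as an enol; 1, 4, 8 and 14 are taken as commercial.

## Route

Step 1
Reactants: 1 orsellinic acid (2,4-dihydroxy-6-methylbenzoic acid)
Product: 3 benzyl 4-(benzyloxy)-2-hydroxy-6-methylbenzoate, via benzyl orsellinate 2 (not isolated)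
Conditions: BnBr (2.05 equiv), K2CO3, DMF, 0 °C to rt
Reagents that add atoms: benzyl bromide, BrCc1ccccc1
Why: Williamson O-alkylation (SN2): the carboxylate and the more acidic, unhindered 4-phenoxide are benzylated, whereas the 2-hydroxyl is hydrogen-bonded to the ester carbonyl and should stay free under carbonate at room temperature; early esterification also removes the risk of decarboxylation of the free acid.

Step 2
Reactants: 3 benzyl 4-(benzyloxy)-2-hydroxy-6-methylbenzoate; 4 chloroacetone
Product: 5 benzyl 4-(benzyloxy)-6-methyl-2-(2-oxopropoxy)benzoate
Conditions: 4 (1.5 equiv), K2CO3, KI (cat.), acetone, reflux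
Reagents that add atoms: none
Why: Williamson etherification assisted by Finkelstein exchange: iodoacetone formed in the flask is a very reactive primary SN2 electrophile, so even the chelated, hindered 2-phenoxide should be alkylated; carbonate is too weak a base to drive the Dieckmann-type attack of the new methylene on the neighbouring benzyl ester.

Step 3
Reactants: 5 benzyl 4-(benzyloxy)-6-methyl-2-(2-oxopropoxy)benzoate
Product: 7 4-hydroxy-6-methyl-2-(2-oxopropoxy)benzoic acid, via benzyl ether acid 6 (not isolated)
Conditions: H2 (1 atm), Pd/C, EtOAc–THF, rt
Reagents that add atoms: none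
Why: Catalytic hydrogenolysis of both benzyl–oxygen bonds under neutral conditions, the ester expected to go first; a dialkyl ketone is not reduced at 1 atm, and the absence of base matters because any alkoxide would cyclise keto ester 5 to a benzofuranone.

Step 4
Reactants: 7 4-hydroxy-6-methyl-2-(2-oxopropoxy)benzoic acid; 8 methyl (E)-but-2-enoate
Product: 10 trans-4-(2-carboxy-5-hydroxy-3-methylphenoxy)-5-methylcyclohexane-1,3-dione (racemic), via Michael adduct 9 (not isolated)
Conditions: KOC(CH3)3 (3.5 equiv), THF–DMSO, 0 °C; then 8 (1.5 equiv), 0 °C to rt; then aq HCl, 0 °C
Reagents that add atoms: none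
Why: Consecutive Michael–Claisen annulation, the closest known type being the dimedone-style [3+3] construction of 4-substituted cyclohexane-1,3-diones from substituted acetones and unsaturated esters. Two equivalents of base turn the acid and the phenol into spectator anions, and the third forms, under equilibrating conditions, the enolate at the oxygen-flanked methylene, the most acidic carbon because of the inductive effect of the aryloxy group. This enolate adds to the β-carbon of 8 (bond b6–b5) to give 9 as its ester enolate; proton transfer generates the methyl-ketone enolate, which attacks the ester in a 6-exo-trig acyl substitution (bond b2–b3), expels methoxide and closes ring B. The product is deprotonated at once to the dione enolate, which makes the sequence irreversible and shields the dione from further attack. The two new stereocentres at b5 and b6 are under thermodynamic control, since b6 is α to a ketone and epimerises in the basic medium, so the diequatorial trans isomer should prevail; both centres are erased in step 5, so the racemic outcome is of no consequence. The selectivity needed is the order of events, Michael addition from the aryloxy methylene and Claisen closure from the methyl group, and the acidity difference between the two α-carbons secures it; the reverse order would show up as a symmetrical 2-aryloxy dione. Chemoselectivity toward ring A is secured because a carboxylate, unlike the ester in 5, cannot be attacked by the side-chain enolate.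

Step 5
Reactants: 10 trans-4-(2-carboxy-5-hydroxy-3-methylphenoxy)-5-methylcyclohexane-1,3-dione
Product: 11 2-(2,4-dihydroxy-6-methylphenoxy)-4-hydroxy-6-methylbenzoic acid
Conditions: Pd(OCOCF3)2 (5 mol%), 2-(dimethylamino)pyridine (10 mol%), TsOH (10 mol%), O2 (1 atm), DMSO, 80 °C
Reagents that add atoms: none
Why: Palladium-catalysed aerobic dehydrogenation: a divalent palladium enolate at b4 or b6 undergoes β-hydride elimination from b5 and O2 reoxidises the palladium hydride; loss of one H2 gives the keto tautomer of the resorcinol, which aromatises at once and erases both stereocentres. Low catalyst and acid loading and a moderate temperature are chosen to spare the free, doubly ortho-substituted benzoic acid.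

Step 6
Reactants: 11 2-(2,4-dihydroxy-6-methylphenoxy)-4-hydroxy-6-methylbenzoic acid
Product: 13 3,8-dihydroxy-1,6-dimethyl-11H-dibenzo[b,e][1,4]dioxepin-11-one, via mixed trifluoroacetic anhydride 12 (not isolated)
Conditions: (CF3CO)2O (1.2 equiv), toluene (dilute), 0 °C to rt; aq NaHCO3 wash
Reagents that add atoms: none
Why: Lactonisation through the mixed anhydride, an acylium-like activation that suits a doubly ortho-substituted benzoic acid: only the b1 hydroxyl, ortho to the ether bridge, can reach the carbonyl and close the seven-membered ring, and the bicarbonate wash returns any phenol that was acylated. Closure to a xanthone, the usual fate of 2-aryloxybenzoic acids, is excluded because both ring B positions ortho to the ether oxygen are substituted.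

Step 7
Reactants: 13 3,8-dihydroxy-1,6-dimethyl-11H-dibenzo[b,e][1,4]dioxepin-11-one; 14 3-methylbut-2-enoic acid
Product: 16 4-desformyl mollicellin A, via b4 aryl enone 15 (not isolated)
Conditions: 14 (1.1 equiv), P2O5/CH3SO3H (Eaton's reagent), 70 °C
Reagents that add atoms: none
Why: One-pot Friedel–Crafts acylation and oxa-Michael closure, the standard synthesis of 2,2-dimethylchroman-4-ones from phenols and 14: the acylium equivalent should attack ring B ortho to the free b3 hydroxyl at b4, which is also para to the lactone oxygen and less deactivated inductively than b2 between two oxygens, and the b3 hydroxyl then adds to enone 15 in a 6-endo-trig closure. Ring A is deactivated by the lactone carbonyl para to its hydroxyl and is expected to stay untouched.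

Step 8
Reactants: 16 4-desformyl mollicellin A
Product: 18 mollicellin A, via chloro(methoxy)methyl arene 17 (not isolated)
Conditions: TiCl4 (3 equiv), Cl2CHOCH3 (1.5 equiv), CH2Cl2, −10 to 0 °C; then aq HCl
Reagents that add atoms: dichloromethyl methyl ether, COC(Cl)Cl; water, O
Why: Rieche formylation: TiCl4 forms the titanium phenoxide at a3 and delivers the electrophile to an ortho position; a4, held between the phenoxide and the ether oxygen, is the chelation-favoured site, as in the formylation of orsellinates to haematommates. Ring B has no free hydroxyl to compete, and hydrolysis of 17 in the work-up gives the hydrogen-bonded salicylaldehyde.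

## Compound list

1 | orsellinic acid (2,4-dihydroxy-6-methylbenzoic acid) | Cc1cc(O)cc(O)c1C(=O)O | starting material
2 | benzyl 2,4-dihydroxy-6-methylbenzoate (benzyl orsellinate) | Cc1cc(O)cc(O)c1C(=O)OCc1ccccc1 | intermediate (not isolated)
3 | benzyl 4-(benzyloxy)-2-hydroxy-6-methylbenzoate | Cc1cc(OCc2ccccc2)cc(O)c1C(=O)OCc1ccccc1 | intermediate
4 | chloroacetone (1-chloropropan-2-one) | CC(=O)CCl | starting material
5 | benzyl 4-(benzyloxy)-6-methyl-2-(2-oxopropoxy)benzoate | Cc1cc(OCc2ccccc2)cc(OCC(C)=O)c1C(=O)OCc1ccccc1 | intermediate
6 | 4-(benzyloxy)-6-methyl-2-(2-oxopropoxy)benzoic acid | Cc1cc(OCc2ccccc2)cc(OCC(C)=O)c1C(=O)O | intermediate (not isolated)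
7 | 4-hydroxy-6-methyl-2-(2-oxopropoxy)benzoic acid | Cc1cc(O)cc(OCC(C)=O)c1C(=O)O | intermediate
8 | methyl (E)-but-2-enoate | C/C=C/C(=O)OC | starting material
9 | 4-hydroxy-2-[(6-methoxy-4-methyl-2,6-dioxohexan-3-yl)oxy]-6-methylbenzoic acid (Michael adduct; mixture of diastereomers, each racemic) | Cc1cc(O)cc(OC(C(C)=O)C(C)CC(=O)OC)c1C(=O)O | intermediate (not isolated)
10 | trans-4-(2-carboxy-5-hydroxy-3-methylphenoxy)-5-methylcyclohexane-1,3-dione (racemic; the 4R,5S enantiomer drawn; aryloxy and methyl trans) | Cc1cc(O)cc(O[C@@H]2[C@@H](C)CC(=O)CC2=O)c1C(=O)O | intermediate
11 | 2-(2,4-dihydroxy-6-methylphenoxy)-4-hydroxy-6-methylbenzoic acid | Cc1cc(O)cc(Oc2c(C)cc(O)cc2O)c1C(=O)O | intermediate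
12 | 2-(2,4-dihydroxy-6-methylphenoxy)-4-hydroxy-6-methylbenzoic trifluoroacetic anhydride | Cc1cc(O)cc(Oc2c(C)cc(O)cc2O)c1C(=O)OC(=O)C(F)(F)F | intermediate (not isolated)
13 | 3,8-dihydroxy-1,6-dimethyl-11H-dibenzo[b,e][1,4]dioxepin-11-one | Cc1cc(O)cc2c1C(=O)Oc1cc(O)cc(C)c1O2 | intermediate
14 | 3-methylbut-2-enoic acid | CC(C)=CC(=O)O | starting material
15 | 3,8-dihydroxy-1,6-dimethyl-7-(3-methylbut-2-enoyl)-11H-dibenzo[b,e][1,4]dioxepin-11-one | Cc1cc(O)cc2c1C(=O)Oc1cc(O)c(C(=O)C=C(C)C)c(C)c1O2 | intermediate (not isolated)
16 | 4-desformyl mollicellin A (depsidone with a3 hydroxyl, a4 hydrogen and the 2,2-dimethyl-2,3-dihydropyran-4-one fused at b3–b4) | Cc1cc(O)cc2c1C(=O)Oc1cc3c(c(C)c1O2)C(=O)CC(C)(C)O3 | intermediate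
17 | a4-[chloro(methoxy)methyl] derivative of 16 (racemic at the new carbon) | Cc1cc(O)c(C(Cl)OC)c2c1C(=O)Oc1cc3c(c(C)c1O2)C(=O)CC(C)(C)O3 | intermediate (not isolated)
18 | mollicellin A | Cc1cc(O)c(C=O)c2c1C(=O)Oc1cc3c(c(C)c1O2)C(=O)CC(C)(C)O3 | target

## Step count and least certain steps

Total step count: 8. Longest linear sequence: 8 steps (1 to 18); the route is linear, with 4, 8 and 14 entering as commercial reagents.

Step 4 (key step). The conjugate addition of a hindered, stabilised trianionic enolate to a β-substituted, weakly electrophilic ester may be slow, which would let base-induced self-condensation of 8 (γ-deprotonation) or leakage through the less hindered methyl-side enolate compete; the sequence may also stall at 9. Fallback: starting from 7, the acceptor is changed to commercial dimethyl ethylidenemalonate under classical conditions (NaOCH3, CH3OH, reflux). The far more electrophilic alkylidenemalonate should take up the enolate readily and the methyl-ketone enolate closes onto one ester, giving methyl 5-(2-carboxy-5-hydroxy-3-methylphenoxy)-6-methyl-2,4-dioxocyclohexane-1-carboxylate F1. Saponification, acidification and gentle warming (aq NaOH; then HCl, 50 °C) remove the extra carboxyl and return the route to 10.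

Step 5. Palladium-mediated or acid-promoted loss of CO2 from the electron-rich, doubly ortho-substituted benzoic acid, sequestration of the catalyst by the β-diketonate, and over-oxidation of the electron-rich product are the likely failures. Fallback: starting from 10, persilylation ((CH3)3SiOSO2CF3, N(C2H5)3, CH2Cl2, 0 °C) converts acid, phenol and dione into trimethylsilyl 2-{[6-methyl-2,4-bis(trimethylsilyloxy)cyclohexa-1,3-dien-1-yl]oxy}-6-methyl-4-(trimethylsilyloxy)benzoate F2. After removal of the amine salts, DDQ (1 equiv, rt) abstracts hydride from the diene to give the aromatic trimethylsilyl 2-[6-methyl-2,4-bis(trimethylsilyloxy)phenoxy]-6-methyl-4-(trimethylsilyloxy)benzoate F3. Methanolysis with a trace of acid frees 11, with neither palladium nor heat.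

Step 7. Acylation at b2 in place of b4 is the main risk, because the b1 oxygen is acylated and no longer directs para; O-acylation of the a3 hydroxyl and conjugate C-alkylation leading to a dihydrocoumarin are secondary risks. Fallback: starting from 11, before the lactone is closed, Hoesch acylation with acetonitrile (ZnCl2, HCl, Et2O, 0 °C) should occur at b4, para to the still free b1 hydroxyl, as with 5-methylresorcinol itself. It gives 1-[3-(2-carboxy-5-hydroxy-3-methylphenoxy)-4,6-dihydroxy-2-methylphenyl]ethan-1-iminium chloride F4, which warm water hydrolyses to 2-(3-acetyl-4,6-dihydroxy-2-methylphenoxy)-4-hydroxy-6-methylbenzoic acid F5. Kabbe condensation (acetone, pyrrolidine, toluene, reflux) closes the pyranone through the b3 oxygen to 4-hydroxy-2-[(7-hydroxy-2,2,5-trimethyl-4-oxo-3,4-dihydro-2H-chromen-6-yl)oxy]-6-methylbenzoic acid F6. Lactonisation with (CF3CO)2O as in step 6 then returns the route to 16.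

Step 8. Electrophilic attack at a2 (ortho to the hydroxyl and para to the ether oxygen) may compete with the chelation-directed attack at a4, and the Lewis acid may open the pyranone. Fallback: starting from 16, bromination with N-bromosuccinimide (CH3CN, 0 °C) is expected to take the same intrinsically favoured a2 position and give the a2-bromo derivative of 16 F7. With a2 blocked, TiCl4/Cl2CHOCH3 can only formylate a4 and gives a2-bromo mollicellin A F8. Transfer hydrodebromination (Pd(OAc)2, P(C6H5)3, HCO2Na, DMF, 80 °C), which does not reduce aldehydes, arrives at 18.

Step 2. Incomplete alkylation of the chelated, hindered hydroxyl and base-induced Dieckmann-type closure of 5 onto its own benzyl ester during prolonged heating are the risks. Fallback: starting from 3, alkylation with 3-bromo-2-methylprop-1-ene (K2CO3, DMF, 50 °C) gives benzyl 4-(benzyloxy)-6-methyl-2-[(2-methylprop-2-en-1-yl)oxy]benzoate F9, which has no enolisable ketone and cannot cyclise. Lemieux–Johnson cleavage (OsO4 cat., NaIO4, 2,6-lutidine, dioxane–H2O) then unveils the ketone under near-neutral conditions and returns the route to 5.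

## Further compounds

F1 | step 4 | methyl 5-(2-carboxy-5-hydroxy-3-methylphenoxy)-6-methyl-2,4-dioxocyclohexane-1-carboxylate (mixture of diastereomers) | Cc1cc(O)cc(OC2C(C)C(C(=O)OC)C(=O)CC2=O)c1C(=O)O
F2 | step 5 | trimethylsilyl 2-{[6-methyl-2,4-bis(trimethylsilyloxy)cyclohexa-1,3-dien-1-yl]oxy}-6-methyl-4-(trimethylsilyloxy)benzoate (racemic) | Cc1cc(O[Si](C)(C)C)cc(OC2=C(O[Si](C)(C)C)C=C(O[Si](C)(C)C)CC2C)c1C(=O)O[Si](C)(C)C
F3 | step 5 | trimethylsilyl 2-[6-methyl-2,4-bis(trimethylsilyloxy)phenoxy]-6-methyl-4-(trimethylsilyloxy)benzoate | Cc1cc(O[Si](C)(C)C)cc(Oc2c(C)cc(O[Si](C)(C)C)cc2O[Si](C)(C)C)c1C(=O)O[Si](C)(C)C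
F4 | step 7 | 1-[3-(2-carboxy-5-hydroxy-3-methylphenoxy)-4,6-dihydroxy-2-methylphenyl]ethan-1-iminium chloride | Cc1cc(O)cc(Oc2c(C)c(C(C)=[NH2+])c(O)cc2O)c1C(=O)O.[Cl-]
F5 | step 7 | 2-(3-acetyl-4,6-dihydroxy-2-methylphenoxy)-4-hydroxy-6-methylbenzoic acid | Cc1cc(O)cc(Oc2c(C)c(C(C)=O)c(O)cc2O)c1C(=O)O
F6 | step 7 | 4-hydroxy-2-[(7-hydroxy-2,2,5-trimethyl-4-oxo-3,4-dihydro-2H-chromen-6-yl)oxy]-6-methylbenzoic acid | Cc1cc(O)cc(Oc2c(O)cc3OC(C)(C)CC(=O)c3c2C)c1C(=O)O
F7 | step 8 | a2-bromo derivative of 16 | Cc1c(Br)c(O)cc2c1C(=O)Oc1cc3c(c(C)c1O2)C(=O)CC(C)(C)O3
F8 | step 8 | a2-bromo mollicellin A | Cc1c(Br)c(O)c(C=O)c2c1C(=O)Oc1cc3c(c(C)c1O2)C(=O)CC(C)(C)O3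
F9 | step 2 | benzyl 4-(benzyloxy)-6-methyl-2-[(2-methylprop-2-en-1-yl)oxy]benzoate | Cc1cc(OCc2ccccc2)cc(OCC(C)=C)c1C(=O)OCc1ccccc1
A1 | alternative 1 | 2-[(7-hydroxy-2,2,5-trimethyl-4-oxo-3,4-dihydro-2H-chromen-6-yl)oxy]-3-iodo-6-methoxy-4-methylbenzaldehyde | Cc1cc(OC)c(C=O)c(Oc2c(O)cc3OC(C)(C)CC(=O)c3c2C)c1I
A2 | alternative 1 | mollicellin A a3-methyl ether | Cc1cc(OC)c(C=O)c2c1C(=O)Oc1cc3c(c(C)c1O2)C(=O)CC(C)(C)O3
A3 | alternative 2 | 5-(benzyloxy)-3-methyl-2-{[3-(triisopropylsilyloxy)prop-1-yn-1-yl]oxy}phenyl 2-diazo-4-methyl-3-oxopent-4-enoate | C=C(C)C(=O)C(=[N+]=[N-])C(=O)Oc1cc(OCc2ccccc2)cc(C)c1OC#CCO[Si](C(C)C)(C(C)C)C(C)C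
A4 | alternative 2 | 8-(benzyloxy)-3-hydroxy-1,6-dimethyl-4-{[(triisopropylsilyl)oxy]methyl}-11H-dibenzo[b,e][1,4]dioxepin-11-one | Cc1cc(O)c(CO[Si](C(C)C)(C(C)C)C(C)C)c2c1C(=O)Oc1cc(OCc3ccccc3)cc(C)c1O2
A5 | alternative 3 | 2,2-dimethyl-6-(2,4-dioxopentyl)-4H-1,3-dioxin-4-one | CC(=O)CC(=O)CC1=CC(=O)OC(C)(C)O1
A6 | alternative 3 | 6-bromo-7-hydroxy-2,2,5-trimethyl-2,3-dihydro-4H-chromen-4-one | Cc1c(Br)c(O)cc2OC(C)(C)CC(=O)c12
A7 | alternative 3 | 6-bromo-2,2,5-trimethyl-4-oxo-3,4-dihydro-2H-chromen-7-yl 2,4-dihydroxy-6-methylbenzoate | Cc1cc(O)cc(O)c1C(=O)Oc1cc2OC(C)(C)CC(=O)c2c(C)c1Br
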